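You read these flasks at 8.0 d, as the end of a run or as the average stay in the tank, and target goes on turning into over-reaction product until you read.

| setting | north-west | north-east | east | west |
|---|---|---|---|---|
| starting material | 42 mM | 42 mM | 42 mM | 42 mM (fed, over 6.40 d) |
| second substrate | 42.0 mM | 42.0 mM (fed, over 6.40 d) | 42.0 mM | 42.0 mM |
| enzyme | 4.2 µM | 4.2 µM | 4.2 µM | 4.2 µM |
| remark | a single well-mixed tank run continuously and read at steady state, 8.0 d in it on average | a stirred flask in which second substrate is dosed at a steady rate over 6.40 d without added volume, worked up at 8.0 d | everything together in a closed stirred flask, run for 8.0 d | a stirred flask in which starting material is dosed at a steady rate over 6.40 d without added volume, worked up at 8.0 d |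
| time |  | 8.0 d | 8.0 d | 8.0 d |

    target → over-reaction product (k1 = 0.0268 h⁻¹)
    complex A → enzyme + target (k2 = 557 h⁻¹)
    second substrate + enzyme ⇌ complex B (K3 = 21.2 M⁻¹, k3 = 2.26 × 10⁶ M⁻¹ h⁻¹)
    complex B → enzyme + second product (k4 = 1360 h⁻¹)
    starting material + enzyme ⇌ complex A (K5 = 33 M⁻¹, k5 = 6.45 × 10⁵ M⁻¹ h⁻¹)
    enzyme → spent catalyst (k6 = 2.76 × 10⁻⁵ h⁻¹)

- the set-up with the highest share of target in all that became target or over-reaction product, at the outlet or at the end ("none" if the first two lie within 2 percentage points) (north-west / north-east / east / west / none)
- share of target in all that became target or over-reaction product, at the outlet or at the end, north-west
- share of target in all that became target or over-reaction product, at the outlet or at the end, north-east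
- share of target in all that became target or over-reaction product, at the outlet or at the end, east
- share of target in all that became target or over-reaction product, at the outlet or at the end, west

- the stated concentrations are those of everything mixed, before any reaction; amounts are the same in each set-up
- the feed brings no volume worth counting
- run time (north-east): 8.0 d

Two times matter: the mean life of target against its loss to over-reaction product, 37.3 h, and the time you hold it, 8.0 d. The life is shorter than the hold, while the enzyme's own half-life, 1050 d, is far longer than the hold, so you leave enzyme loss aside. The ratio of the two times is 5.15. Dividing by 2.3 gives the decades of hold, 2.24: the powers of ten by which target born at the start has shrunk when you read.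

In a closed flask, that makes 0.582% the floor of the share, and target born later loses fewer decades. East and north-east, with starting material present from the start, should therefore lie above it. In the north-west tank, target leaves by two first-order ways, washout and loss, so the share is 16.3%. In west, counting target as born the moment its starting material is dosed gives 8.54%, and any lag raises that. This reckoning stops there, with the lag in west not reckoned, and its pick is north-west, whose share stands above that west figure.

The forecast names north-west, with 16.3% for north-west, 1.27% for north-east, 1.42% for east and 13.2% for west, noting “so over-reaction dominates”. Its west figure stands above this reckoning's.

The simulation gives north-west: 16.3% for north-west, 1.27% for north-east, 1.42% for east and 13.2% for west.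

East reads 0.387 decades above the floor, as if all its target had been born 1.39 d after the start. The north-east flask has not come to rest at 8.0 d: target stands at 1.27% of the starting material charged, and 0.062% of the second substrate remains. In north-east, ten times the time makes 22.4 decades of hold, and at 80.0 d the share reads 0%, with over-reaction product at 100%. Spent catalyst in north-east meanwhile goes from 0.459% to 5.09% of the catalyst charged.

(The constants are assumed; what happens was integrated by code.)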